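**Plan**

- The target is 7,4'-dihydroxy-3,5,6,8-tetramethoxyflavone, described with flavone numbering: O1, C2–C4, C4a, C5–C8, C8a, and rings A, B and C.
- The retrosynthesis first removes the two O-benzyl protecting groups, the 3-O-methyl group and the C3–O bond. It then cuts ring C at C4a–C4, C4–C3 and O1–C2.
- Enabling feature: C4 is a single carbonyl carbon between aryl carbon C4a and C3. C2–C3 is at the alkyne oxidation level with ring B on C2, and O1 sits on C8a, ortho to C4a. Ring C is therefore a 2-iodophenol plus CO plus a terminal arylalkyne.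
- Forward, ring A is bought as 2,4,5-trimethoxybenzaldehyde and raised to the pentaoxygenated iodophenol (CHO to OH, one C–H to O-benzyl, the last C–H to iodide). Ring B arrives with the alkyne.
- Ring C is the only ring formed, in one three-component operation. C3–H then becomes C3–OMe, and hydrogenolysis frees the 7- and 4'-hydroxyls.
- The target has no stereocentre. Only regiochemistry must be controlled: the site of lithiation, the site of iodination, and 6-endo versus 5-exo closure.

Key step: step 7

Assumption: the enaminone intermediate of step 7 is drawn as its E isomer. Its push–pull double bond rotates readily at the reaction temperature, so the geometry has no bearing on ring closure.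

**Step 1**
Reactants: 1 2,4,5-trimethoxybenzaldehyde
Product: 3 2,4,5-trimethoxyphenol, via aryl formate 2 (not isolated)
Conditions: 30% aq. H2O2, cat. H2SO4, MeOH, rt
Reagents that add atoms: hydrogen peroxide, OO
Why: Acid-catalysed Dakin oxidation, in which the peroxyhemiacetal of the electron-rich aldehyde undergoes aryl migration to formate 2, methanol cleaves 2 in the same flask, and the acidic medium spares the easily oxidised phenol from the phenoxide chemistry of the alkaline variant.

**Step 2**
Reactants: 3 2,4,5-trimethoxyphenol
Product: 4 triisopropyl(2,4,5-trimethoxyphenoxy)silane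
Conditions: TIPSCl, imidazole, DMF, rt
Reagents that add atoms: triisopropylsilyl chloride, CC(C)[Si](Cl)(C(C)C)C(C)C
Why: Imidazole-promoted O-silylation of a phenol, with the triisopropylsilyl group chosen because it survives n-BuLi, binds lithium poorly and screens the ring hydrogen beside it in step 3.

**Step 3**
Reactants: 4 triisopropyl(2,4,5-trimethoxyphenoxy)silane
Product: 7 2,3,6-trimethoxy-5-(triisopropylsilyloxy)phenol, via aryllithium 5 (not isolated), via dimethyl arylboronate 6 (not isolated)
Conditions: n-BuLi, TMEDA, THF, 0 °C; B(OMe)3, −78 °C to rt; AcOH, 30% aq. H2O2, 0 °C to rt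
Reagents that add atoms: hydrogen peroxide, OO (the new oxygen of 7); n-butyllithium, [Li]CCCC (lithium of 5 only); trimethyl borate, COB(OC)OC (boron and methoxy groups of 6 only)
Why: Directed ortho-metalation followed by borylation–oxidation, in which the hydrogen between the two methoxy groups is acidified and its lithium chelated from both sides, the other ring hydrogen is shielded by the bulky silyl ether, and acetic-acid-buffered peroxide converts C–B into C–O by 1,2-aryl migration without touching the silyl ether.

**Step 4**
Reactants: 7 2,3,6-trimethoxy-5-(triisopropylsilyloxy)phenol; 8 benzyl bromide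
Product: 9 [3-(benzyloxy)-2,4,5-trimethoxyphenoxy]triisopropylsilane
Conditions: K2CO3, DMF, rt
Reagents that add atoms: none
Why: Williamson ether synthesis of a 2,6-dimethoxyphenol-type hydroxyl with a reactive benzylic bromide, under carbonate conditions that the hindered aryl silyl ether tolerates.

**Step 5**
Reactants: 9 [3-(benzyloxy)-2,4,5-trimethoxyphenoxy]triisopropylsilane
Product: 10 3-(benzyloxy)-2,4,5-trimethoxyphenol
Conditions: TBAF, AcOH, THF, 0 °C
Reagents that add atoms: none
Why: Fluoride-mediated desilylation driven by Si–F bond formation, buffered with acetic acid so that the air-sensitive phenoxide is protonated at once, while benzyl and methyl ethers are inert.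

**Step 6**
Reactants: 10 3-(benzyloxy)-2,4,5-trimethoxyphenol
Product: 11 3-(benzyloxy)-6-iodo-2,4,5-trimethoxyphenol
Conditions: NIS (1.0 equiv), MeCN, 0 °C, dark
Reagents that add atoms: N-iodosuccinimide, O=C1CCC(=O)N1I
Why: Electrophilic aromatic iodination at the only ring hydrogen left, which lies ortho to the free hydroxyl of a pentaoxygenated ring and is far more reactive than the benzyl phenyl ring, with one equivalent of a mild iodonium source at low temperature to hold back oxidation.

**Step 7**
Reactants: 11 3-(benzyloxy)-6-iodo-2,4,5-trimethoxyphenol; 12 1-(benzyloxy)-4-ethynylbenzene; 13 carbon monoxide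
Product: 16 7-(benzyloxy)-2-[4-(benzyloxy)phenyl]-5,6,8-trimethoxy-4H-chromen-4-one, via ynone 14 (not isolated), via enaminone 15 (not isolated)
Conditions: PdCl2(PPh3)2 (5 mol %), CO (20 bar), Et2NH, 120 °C, autoclave, no copper salt
Reagents that add atoms: diethylamine, CCNCC (its atoms stand in intermediate 15 only and leave again on ring closure)
Why: Zerovalent palladium generated from PdCl2(PPh3)2 inserts into the carbon–iodine bond of 11, CO insertion gives an aroylpalladium iodide, and amine-assisted transfer of the acetylide of 12 followed by reductive elimination releases ynone 14, which forms C4a–C4 and C4–C3. Diethylamine then adds to the β-carbon of 14 to give enaminone 15, whose ortho hydroxyl attacks the same carbon and expels the amine, which forms O1–C2. The closest known reaction type is the carbonylative Sonogashira-type annulation of 2-iodophenols with terminal alkynes to flavones in a secondary amine as solvent. Ring C closes in the 6-endo mode (a 6-endo-trig addition–elimination on 15, equal in outcome to a 6-endo-dig closure of 14), and no stereocentre is created. Two selectivities are needed: carbonylation before alkynylation, secured by the copper-free medium, the CO pressure and the ready CO uptake of an electron-rich arylpalladium, and flavone over aurone (5-exo), secured because conversion of 14 into 15 leaves C2 as the only electrophilic carbon within reach of the phenol. The hydroxyl and 5-methoxy groups flanking the halogen slow oxidative addition, which is why an iodide, 120 °C and a raised catalyst loading are chosen.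

**Step 8**
Reactants: 16 7-(benzyloxy)-2-[4-(benzyloxy)phenyl]-5,6,8-trimethoxy-4H-chromen-4-one
Product: 19 7-(benzyloxy)-2-[4-(benzyloxy)phenyl]-3-hydroxy-5,6,8-trimethoxy-4H-chromen-4-one, via 3-lithioflavone 17 (not isolated), via flavon-3-ylboronate 18 (not isolated)
Conditions: LDA, THF, −78 °C; B(OMe)3, −78 °C to rt; AcOH, 30% aq. H2O2, 0 °C to rt
Reagents that add atoms: hydrogen peroxide, OO (the new oxygen of 19); lithium diisopropylamide, CC(C)N([Li])C(C)C (lithium of 17 only); trimethyl borate, COB(OC)OC (boron and methoxy groups of 18 only)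
Why: Deprotonative lithiation of a flavone at C3, where the vinylic hydrogen is acidified and the lithium held by the C4 carbonyl oxygen, followed by borylation–oxidation, a known route from flavones to flavonols that at −78 °C should leave the benzylic C–H bonds and the pyranone ring alone.

**Step 9**
Reactants: 19 7-(benzyloxy)-2-[4-(benzyloxy)phenyl]-3-hydroxy-5,6,8-trimethoxy-4H-chromen-4-one
Product: 20 7-(benzyloxy)-2-[4-(benzyloxy)phenyl]-3,5,6,8-tetramethoxy-4H-chromen-4-one
Conditions: MeI, K2CO3, acetone, reflux
Reagents that add atoms: methyl iodide, CI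
Why: Williamson-type O-methylation of the only free hydroxyl group, the acidic enolic 3-OH, for which carbonate and methyl iodide are the standard flavonol conditions.

**Step 10**
Reactants: 20 7-(benzyloxy)-2-[4-(benzyloxy)phenyl]-3,5,6,8-tetramethoxy-4H-chromen-4-one
Product: 21 7-hydroxy-2-(4-hydroxyphenyl)-3,5,6,8-tetramethoxy-4H-chromen-4-one (CNP0539397.0)
Conditions: H2 (1 atm), 10% Pd/C, EtOAc–MeOH, rt
Reagents that add atoms: none
Why: Catalytic hydrogenolysis of the two aryl benzyl ethers, under which aryl methyl ethers and the tetrasubstituted, vinylogous-ester C2–C3 double bond of a 3-methoxyflavone are not reduced at atmospheric pressure.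

**Compound list**

1 | 2,4,5-trimethoxybenzaldehyde | COc1cc(OC)c(C=O)cc1OC | starting material
2 | 2,4,5-trimethoxyphenyl formate | COc1cc(OC)c(OC=O)cc1OC | intermediate
3 | 2,4,5-trimethoxyphenol | COc1cc(OC)c(O)cc1OC | intermediate
4 | triisopropyl(2,4,5-trimethoxyphenoxy)silane | COc1cc(OC)c(O[Si](C(C)C)(C(C)C)C(C)C)cc1OC | intermediate
5 | [2,3,6-trimethoxy-5-(triisopropylsilyloxy)phenyl]lithium | COc1c([Li])c(OC)c(O[Si](C(C)C)(C(C)C)C(C)C)cc1OC | intermediate
6 | dimethyl [2,3,6-trimethoxy-5-(triisopropylsilyloxy)phenyl]boronate | COc1c(B(OC)OC)c(OC)c(O[Si](C(C)C)(C(C)C)C(C)C)cc1OC | intermediate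
7 | 2,3,6-trimethoxy-5-(triisopropylsilyloxy)phenol | COc1c(O)c(OC)c(O[Si](C(C)C)(C(C)C)C(C)C)cc1OC | intermediate
8 | benzyl bromide | BrCc1ccccc1 | starting material
9 | [3-(benzyloxy)-2,4,5-trimethoxyphenoxy]triisopropylsilane | COc1c(OCc2ccccc2)c(OC)c(O[Si](C(C)C)(C(C)C)C(C)C)cc1OC | intermediate
10 | 3-(benzyloxy)-2,4,5-trimethoxyphenol | COc1c(OCc2ccccc2)c(OC)c(O)cc1OC | intermediate
11 | 3-(benzyloxy)-6-iodo-2,4,5-trimethoxyphenol | COc1c(OCc2ccccc2)c(OC)c(O)c(I)c1OC | intermediate
12 | 1-(benzyloxy)-4-ethynylbenzene | C#Cc1ccc(OCc2ccccc2)cc1 | starting material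
13 | carbon monoxide | [C-]#[O+] | starting material
14 | 1-[4-(benzyloxy)-2-hydroxy-3,5,6-trimethoxyphenyl]-3-[4-(benzyloxy)phenyl]prop-2-yn-1-one | COc1c(OCc2ccccc2)c(OC)c(O)c(C(=O)C#Cc2ccc(OCc3ccccc3)cc2)c1OC | intermediate
15 | (E)-1-[4-(benzyloxy)-2-hydroxy-3,5,6-trimethoxyphenyl]-3-[4-(benzyloxy)phenyl]-3-(diethylamino)prop-2-en-1-one | CCN(CC)/C(c1ccc(OCc2ccccc2)cc1)=C/C(=O)c1c(O)c(OC)c(OCc2ccccc2)c(OC)c1OC | intermediate
16 | 7-(benzyloxy)-2-[4-(benzyloxy)phenyl]-5,6,8-trimethoxy-4H-chromen-4-one | COc1c(OCc2ccccc2)c(OC)c2oc(-c3ccc(OCc4ccccc4)cc3)cc(=O)c2c1OC | intermediate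
17 | {7-(benzyloxy)-2-[4-(benzyloxy)phenyl]-5,6,8-trimethoxy-4-oxo-4H-chromen-3-yl}lithium | COc1c(OCc2ccccc2)c(OC)c2oc(-c3ccc(OCc4ccccc4)cc3)c([Li])c(=O)c2c1OC | intermediate
18 | dimethyl {7-(benzyloxy)-2-[4-(benzyloxy)phenyl]-5,6,8-trimethoxy-4-oxo-4H-chromen-3-yl}boronate | COc1c(OCc2ccccc2)c(OC)c2oc(-c3ccc(OCc4ccccc4)cc3)c(B(OC)OC)c(=O)c2c1OC | intermediate
19 | 7-(benzyloxy)-2-[4-(benzyloxy)phenyl]-3-hydroxy-5,6,8-trimethoxy-4H-chromen-4-one | COc1c(OCc2ccccc2)c(OC)c2oc(-c3ccc(OCc4ccccc4)cc3)c(O)c(=O)c2c1OC | intermediate
20 | 7-(benzyloxy)-2-[4-(benzyloxy)phenyl]-3,5,6,8-tetramethoxy-4H-chromen-4-one | COc1c(OCc2ccccc2)c(OC)c2oc(-c3ccc(OCc4ccccc4)cc3)c(OC)c(=O)c2c1OC | intermediate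
21 | 7-hydroxy-2-(4-hydroxyphenyl)-3,5,6,8-tetramethoxy-4H-chromen-4-one | COc1c(O)c(OC)c2oc(-c3ccc(O)cc3)c(OC)c(=O)c2c1OC | target

Total step count: 10
Longest linear sequence: 10 steps (1 to 21). Compounds 8, 12 and 13 are bought and enter directly.

**Steps most likely to fail**

**Step 7.** Oxidative addition into the doubly ortho-flanked, electron-rich carbon–iodine bond may be very slow. Three processes could then outrun ynone formation: capture of the aroylpalladium by diethylamine (aminocarbonylation), CO-free alkynylation with closure to a benzofuran, or reductive loss of iodine. The fallback sets out from 11 and 12 and forms C4a–C4 by polar organometallic acylation instead of catalysis. Alkyne 12 is deprotonated with n-BuLi and acylated with N-methoxy-N-methylcarbamoyl chloride to give 3-[4-(benzyloxy)phenyl]-N-methoxy-N-methylprop-2-ynamide F1. Iodophenol 11 is converted with MeMgCl and LiCl into its magnesium phenoxide. Iodine–magnesium exchange with i-PrMgCl·LiCl then gives chloromagnesium 3-(benzyloxy)-6-(chloromagnesio)-2,4,5-trimethoxyphenoxide F2, which adds to F1. Acidic work-up gives ynone 14, now isolated. Warming 14 with diethylamine in ethanol closes it through 15 to 16, where the route is rejoined.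

**Step 8.** Deprotonation at C3 may be incomplete. It may also be overtaken by benzylic deprotonation with Wittig rearrangement or by opening of the pyranone, and the crowded C3 anion may be borylated only sluggishly. The fallback sets out from 16 and brings in the oxygen electrophilically. Dimethyldioxirane in acetone–CH2Cl2 at 0 °C epoxidises the C2–C3 double bond to racemic cis-fused 7-(benzyloxy)-2-[4-(benzyloxy)phenyl]-2,3-epoxy-5,6,8-trimethoxychroman-4-one F3. Catalytic p-TsOH opens F3 at the oxygen- and aryl-stabilised C2, and loss of the C3 proton gives flavonol 19, where the route is rejoined.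

**Step 6.** Phenol 10 behaves as a hydroquinone monoether towards oxidants. Electron transfer to the iodinating agent with loss of a methyl group (quinone formation), or oxidative coupling, may therefore compete with ring substitution. The fallback sets out from silyl ether 9, in which the phenol oxygen is still masked. Iodine and silver trifluoroacetate in CH2Cl2 at 0 °C iodinate the single free ring position to give [3-(benzyloxy)-6-iodo-2,4,5-trimethoxyphenoxy]triisopropylsilane F4. TBAF with AcOH in THF then frees iodophenol 11, where the route is rejoined.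

**Further compounds**

F1 | step 7 | 3-[4-(benzyloxy)phenyl]-N-methoxy-N-methylprop-2-ynamide | CON(C)C(=O)C#Cc1ccc(OCc2ccccc2)cc1
F2 | step 7 | chloromagnesium 3-(benzyloxy)-6-(chloromagnesio)-2,4,5-trimethoxyphenoxide | COc1c(OCc2ccccc2)c(OC)c(O[Mg]Cl)c([Mg]Cl)c1OC
F3 | step 8 | racemic cis-fused 7-(benzyloxy)-2-[4-(benzyloxy)phenyl]-2,3-epoxy-5,6,8-trimethoxychroman-4-one (one enantiomer drawn) | COc1c(OCc2ccccc2)c(OC)c2O[C@@]3(c4ccc(OCc5ccccc5)cc4)O[C@H]3C(=O)c2c1OC
F4 | step 6 | [3-(benzyloxy)-6-iodo-2,4,5-trimethoxyphenoxy]triisopropylsilane | COc1c(OCc2ccccc2)c(OC)c(O[Si](C(C)C)(C(C)C)C(C)C)c(I)c1OC
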